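The target is cut at C13–C14: a Stork–Danheiser addition joins an oxepane-fused cyclohexyl iodide to a hydroazulenone. That hydroazulene, the cyclopentane C21–C25 fused to the cycloheptane C14/C16/C18/C20/C21/C22/C28, is read as a benzene ring enlarged by one carbon. An intramolecular Buchner reaction of an aryl diazoketone inserts carbene carbon C21 into the C20–C22 arene bond, closing both rings, forming C21–C22 and C20–C21 and setting C21 in one operation. The precursor is 1-diazo-4-arylbutan-2-one 12, whose ring oxygens are differentiated (O14 silyl, O18 methyl) so that C14 alone is later unmasked as the ketone.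

Key step: step 9

Remarks on the chemistry and assumptions
- Atom labels such as C14 or C21 are the positions of the atoms in the target SMILES.
- The ring-expanded ketone that keeps the C21 stereocentre is the 8aH tautomer, a 3,8a-dihydroazulen-1(2H)-one. The conjugated 3,4-dihydro tautomer has lost that centre and must not form.
- Precursor design: the formyl group that becomes the C28 methyl also directs removal of the neighbouring O-methyl group. O14 then carries a silyl group and O18 a methyl group, so fluoride later gives the β-methoxy enone with its carbonyl at C14 directly.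
- The bis(oxazoline) is used as the enantiomer that gives the 8aR ketone.
- Assumption: 1, 2, 10, 21, 22 and 24 are catalogue chemicals.

Step 1
Reactants: 1 3,5-dimethoxy-4-methylbenzaldehyde; 2 triethyl phosphonoacetate
Product: 3 ethyl (2E)-3-(3,5-dimethoxy-4-methylphenyl)prop-2-enoate
Conditions: NaH, THF, 0 °C to rt
Reagents that add atoms: none
Why: Horner–Wadsworth–Emmons olefination of an aromatic aldehyde by a stabilised phosphonate anion should give the E-cinnamate cleanly.

Step 2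
Reactants: 3 ethyl (2E)-3-(3,5-dimethoxy-4-methylphenyl)prop-2-enoate
Product: 4 ethyl 3-(3,5-dimethoxy-4-methylphenyl)propanoate
Conditions: H2 (1 atm), Pd/C, EtOAc, rt
Reagents that add atoms: none
Why: Heterogeneous catalytic hydrogenation should saturate the conjugated alkene and leave arene and ester alone.

Step 3
Reactants: 4 ethyl 3-(3,5-dimethoxy-4-methylphenyl)propanoate
Product: 5 ethyl 3-(2-formyl-3,5-dimethoxy-4-methylphenyl)propanoate
Conditions: Cl2CHOMe, TiCl4, CH2Cl2, −10 to 0 °C; then H2O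
Reagents that add atoms: dichloromethyl methyl ether, COC(Cl)Cl; water, O
Why: Rieche formylation (electrophilic aromatic substitution) can only take one of the two equivalent free ring positions, each ortho to one methoxy group and para to the other, which puts the future C28 methyl carbon next to the side chain.

Step 4
Reactants: 5 ethyl 3-(2-formyl-3,5-dimethoxy-4-methylphenyl)propanoate
Product: 6 ethyl 3-(2-formyl-3-hydroxy-5-methoxy-4-methylphenyl)propanoate
Conditions: BCl3 (1.2 equiv), CH2Cl2, −78 to 0 °C; then H2O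
Reagents that add atoms: none
Why: Chelation-controlled aryl methyl ether cleavage: boron bound to the formyl oxygen should deliver chloride only to the neighbouring O-methyl group (future O14), while the para methoxy group (future O18) and the ethyl ester stay intact.

Step 5
Reactants: 6 ethyl 3-(2-formyl-3-hydroxy-5-methoxy-4-methylphenyl)propanoate
Product: 7 ethyl 3-(3-hydroxy-5-methoxy-2,4-dimethylphenyl)propanoate
Conditions: H2 (3 atm), Pd/C, AcOH, rt
Reagents that add atoms: none
Why: Benzylic hydrogenolysis of an electron-rich ortho-hydroxy benzaldehyde (through the benzylic alcohol) should give the aryl methyl group and complete the 2,4-dimethyl pattern.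

Step 6
Reactants: 7 ethyl 3-(3-hydroxy-5-methoxy-2,4-dimethylphenyl)propanoate
Product: 8 ethyl 3-{5-methoxy-2,4-dimethyl-3-[(triisopropylsilyl)oxy]phenyl}propanoate
Conditions: i-Pr3SiOTf, 2,6-lutidine, CH2Cl2, 0 °C to rt
Reagents that add atoms: triisopropylsilyl triflate, CC(C)[Si](OS(=O)(=O)C(F)(F)F)(C(C)C)C(C)C
Why: Silylation of the hindered phenol with a silyl triflate and a hindered pyridine base should give a robust aryl silyl ether that survives steps 7 to 9 and later marks O14 for fluoride cleavage.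

Step 7
Reactants: 8 ethyl 3-{5-methoxy-2,4-dimethyl-3-[(triisopropylsilyl)oxy]phenyl}propanoate
Product: 9 3-{5-methoxy-2,4-dimethyl-3-[(triisopropylsilyl)oxy]phenyl}propanoic acid
Conditions: LiOH, THF/MeOH/H2O, rt; then 1 M HCl to pH 3
Reagents that add atoms: lithium hydroxide, [Li+].[OH-]
Why: Ester saponification; the di-ortho-substituted aryl triisopropylsilyl ether should be stable to aqueous LiOH at rt.

Step 8
Reactants: 9 3-{5-methoxy-2,4-dimethyl-3-[(triisopropylsilyl)oxy]phenyl}propanoic acid; 10 trimethylsilyldiazomethane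
Product: 12 1-diazo-4-{5-methoxy-2,4-dimethyl-3-[(triisopropylsilyl)oxy]phenyl}butan-2-one, via acid chloride 11 (not isolated)
Conditions: (COCl)2, DMF (cat.), CH2Cl2, 0 °C to rt; evaporation; then 10 (2 equiv), MeCN/THF, 0 °C to rt
Reagents that add atoms: oxalyl chloride, O=C(Cl)C(=O)Cl (its chlorine is carried only in 11)
Why: Acid chloride formation and acylation of trimethylsilyldiazomethane (Arndt–Eistert-type diazoketone synthesis, the silyl group leaving with chloride) is the standard entry to terminal α-diazoketones.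

Step 9
Reactants: 12 1-diazo-4-{5-methoxy-2,4-dimethyl-3-[(triisopropylsilyl)oxy]phenyl}butan-2-one
Product: 14 (8aR)-7-methoxy-4,6-dimethyl-5-[(triisopropylsilyl)oxy]-3,8a-dihydroazulen-1(2H)-one, via norcaradiene 13 (not isolated)
Conditions: Cu(MeCN)4PF6 (5 mol %), enantiopure Ph-box [2,2′-(propane-2,2-diyl)bis(4-phenyl-4,5-dihydrooxazole), 6 mol %], Na[B(3,5-(CF3)2C6H3)4] (6 mol %), CH2Cl2, 40 °C, slow addition of 12; filtration through neutral alumina at 0 °C
Reagents that add atoms: none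
Why: Loss of N2 gives a copper carbene at C21 that cyclopropanates the C20–C22 π-bond to norcaradiene 13, and disrotatory 6π electrocyclic opening of its C20–C22 σ-bond gives cycloheptatriene 14. The closest known reaction type is the intramolecular Buchner reaction of 1-diazo-4-arylbutan-2-ones under copper bis(oxazoline) or dirhodium carboxylate catalysis. The five-membered ring (C21–C25) closes in the cyclopropanation, by attack of the tethered carbene on the ipso carbon through the three-atom chain C23–C24–C25, and the seven-membered ring is the benzene ring expanded by C21 in the electrocyclic step. The only new stereocentre, C21, is set by the chiral ligand, which decides the face of the arene that the carbene approaches. The step needs attack at C20–C22 and not at C22–C28, secured by the methyl group on C28, and cyclopropanation in preference to electrophilic substitution at C20, favoured by the mildly electrophilic copper carbene and by the O14 silyl ether being twisted out of conjugation by its two ortho methyl groups. Because C21–H is α to the ketone and allylic, 14 is filtered cold and methylenated at once.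

Step 10
Reactants: 14 (8aR)-7-methoxy-4,6-dimethyl-5-[(triisopropylsilyl)oxy]-3,8a-dihydroazulen-1(2H)-one
Product: 15 triisopropyl{[(8aS)-7-methoxy-4,6-dimethyl-1-methylidene-1,2,3,8a-tetrahydroazulen-5-yl]oxy}silane
Conditions: Cp2Ti(μ-Cl)(μ-CH2)AlMe2 (1.2 equiv), pyridine, THF/toluene, −40 to 0 °C
Reagents that add atoms: the titanium–aluminium methylidene reagent Cp2Ti(μ-Cl)(μ-CH2)AlMe2, C[Al-]1(C)C[Ti](C2C=CC=C2)(C2C=CC=C2)[Cl+]1
Why: Carbonyl methylenation with the titanium methylidene (Tebbe olefination) is non-basic and runs below 0 °C, so it should convert the C25 ketone without epimerising C21 or touching the enol ethers, and it removes the carbonyl that makes C21–H acidic and the triene acid-labile.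

Step 11
Reactants: 15 triisopropyl{[(8aS)-7-methoxy-4,6-dimethyl-1-methylidene-1,2,3,8a-tetrahydroazulen-5-yl]oxy}silane
Product: 16 (8aS)-7-methoxy-4,6-dimethyl-1-methylidene-2,3,8,8a-tetrahydroazulen-5(1H)-one
Conditions: Bu4NF (1.1 equiv), AcOH (1.1 equiv), THF, 0 °C
Reagents that add atoms: none
Why: Fluoride cleavage of the silyl enol ether releases the C14 enolate, whose protonation and equilibration to the conjugated tautomer should give the β-methoxy enone with its carbonyl at C14 and its methoxy group at C18, the methyl enol ether being inert to buffered fluoride.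

Step 12
Reactants: 16 (8aS)-7-methoxy-4,6-dimethyl-1-methylidene-2,3,8,8a-tetrahydroazulen-5(1H)-one
Product: 17 (1R,8aR)-1-hydroxy-7-methoxy-1,4,6-trimethyl-2,3,8,8a-tetrahydroazulen-5(1H)-one
Conditions: Co(acac)2 (20 mol %), PhSiH3 (2.5 equiv), O2 (1 atm), THF, rt
Reagents that add atoms: dioxygen, O=O
Why: Mukaiyama hydration (hydrogen-atom transfer, then O2 capture) is selective for the 1,1-disubstituted alkene over the tetrasubstituted conjugated ones and gives the Markovnikov tertiary alcohol; the C25 radical should be trapped on the face of H21, anti to the C21–C20 bond, which sets 25R (hydroxyl cis to H21).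

Step 13
Reactants: 17 (1R,8aR)-1-hydroxy-7-methoxy-1,4,6-trimethyl-2,3,8,8a-tetrahydroazulen-5(1H)-one
Product: 18 (1R,3aR,4R,8aR)-1-hydroxy-7-methoxy-1,4,6-trimethyl-2,3,3a,4,8,8a-hexahydroazulen-5(1H)-one
Conditions: H2 (1 to 3 atm), [Ir(cod)(PCy3)(py)]PF6 (10 mol %), CH2Cl2, rt
Reagents that add atoms: none
Why: Hydroxyl-directed homogeneous hydrogenation: the iridium cation bound to the C25 hydroxyl should add H2 to the homoallylic C22=C28 bond from the hydroxyl face, setting H22 cis to H21 (22R, cis ring fusion) and leaving the remote β-methoxy enone alkene untouched; the C28 centre formed here is erased in step 15.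

Step 14
Reactants: 18 (1R,3aR,4R,8aR)-1-hydroxy-7-methoxy-1,4,6-trimethyl-2,3,3a,4,8,8a-hexahydroazulen-5(1H)-one
Product: 19 (1R,3aR,4R,8aR)-7-methoxy-1,4,6-trimethyl-1-[(trimethylsilyl)oxy]-2,3,3a,4,8,8a-hexahydroazulen-5(1H)-one
Conditions: 1-(trimethylsilyl)imidazole, CH2Cl2, rt
Reagents that add atoms: 1-(trimethylsilyl)imidazole, C[Si](C)(C)n1ccnc1
Why: O-silylation of the tertiary alcohol with the silylimidazole, which does not enolise the ketone, protects it for the enolate and organolithium steps.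

Step 15
Reactants: 19 (1R,3aR,4R,8aR)-7-methoxy-1,4,6-trimethyl-1-[(trimethylsilyl)oxy]-2,3,3a,4,8,8a-hexahydroazulen-5(1H)-one
Product: 20 (1R,3aR,8aR)-7-methoxy-1,4,4,6-tetramethyl-1-[(trimethylsilyl)oxy]-2,3,3a,4,8,8a-hexahydroazulen-5(1H)-one
Conditions: LiN(i-Pr)2, THF, −78 °C; MeI, DMPU, −78 to −20 °C
Reagents that add atoms: iodomethane, CI
Why: Kinetic α′-deprotonation of the β-alkoxy enone at C28 and C-methylation of the enolate (Stork–Danheiser α′-alkylation) should install the geminal dimethyl group, after which C28 is no longer stereogenic.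

Step 16
Reactants: 21 geranyl bromide; 22 dimethyl (2-oxopropyl)phosphonate
Product: 23 dimethyl [(5E)-6,10-dimethyl-2-oxoundeca-5,9-dien-1-yl]phosphonate
Conditions: NaH, THF, 0 °C; n-BuLi, 0 °C; then 21, 0 °C to rt; 1 M HCl quench
Reagents that add atoms: none
Why: γ-Alkylation of the dianion of a β-ketophosphonate with an allylic bromide (SN2 at the primary carbon) should give the chain-extended ketophosphonate with the E-alkene intact.

Step 17
Reactants: 23 dimethyl [(5E)-6,10-dimethyl-2-oxoundeca-5,9-dien-1-yl]phosphonate; 24 (benzyloxy)acetaldehyde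
Product: 25 (2E,7E)-1-(benzyloxy)-8,12-dimethyltrideca-2,7,11-trien-4-one
Conditions: LiCl, i-Pr2NEt, MeCN, rt
Reagents that add atoms: none
Why: Horner–Wadsworth–Emmons olefination under LiCl/amine conditions should give the E-enone and tolerates the base-sensitive α-alkoxy aldehyde.

Step 18
Reactants: 25 (2E,7E)-1-(benzyloxy)-8,12-dimethyltrideca-2,7,11-trien-4-one
Product: 28 (2E)-1-(benzyloxy)-6-[(2R,3R)-3-{2-[(2R)-3,3-dimethyloxiran-2-yl]ethyl}-3-methyloxiran-2-yl]hex-2-en-4-one, via terminal monoepoxide 26 (not isolated), via internal monoepoxide 27 (not isolated)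
Conditions: D-fructose-derived ketone catalyst (1,2:4,5-di-O-isopropylidene-β-D-erythro-2,3-hexodiulo-2,6-pyranose, 0.6 equiv), KHSO5 (as 2KHSO5·KHSO4·K2SO4), K2CO3, Bu4NHSO4, Na2B4O7 buffer, MeCN/CH2(OMe)2/H2O, 0 °C
Reagents that add atoms: potassium peroxymonosulfate, [K+].[O-]S(=O)(=O)OO
Why: Shi asymmetric epoxidation (chiral dioxirane) oxidises both electron-rich trisubstituted alkenes and not the electron-poor enone; the D-fructose-derived ketone should give the R,R-oxirane from the E-alkene (future C5 and C31) and the R-oxirane at the terminal alkene (future C35).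

Step 19
Reactants: 28 (2E)-1-(benzyloxy)-6-[(2R,3R)-3-{2-[(2R)-3,3-dimethyloxiran-2-yl]ethyl}-3-methyloxiran-2-yl]hex-2-en-4-one
Product: 29 {[(3Z)-6-(benzyloxy)-1-[(2R,3R)-3-{2-[(2R)-3,3-dimethyloxiran-2-yl]ethyl}-3-methyloxiran-2-yl]hex-3-en-3-yl]oxy}triethylsilane
Conditions: Et3SiH, RhCl(PPh3)3 (1 mol %), benzene, 50 °C
Reagents that add atoms: triethylsilane, CC[SiH](CC)CC
Why: Rhodium-catalysed 1,4-hydrosilylation of the enone should give the regiodefined Z-silyl enol ether, nucleophilic at C11, under neutral conditions that spare both oxiranes.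

Step 20
Reactants: 29 {[(3Z)-6-(benzyloxy)-1-[(2R,3R)-3-{2-[(2R)-3,3-dimethyloxiran-2-yl]ethyl}-3-methyloxiran-2-yl]hex-3-en-3-yl]oxy}triethylsilane
Product: 30 (3R,5aR,6R,9aR)-6-[2-(benzyloxy)ethyl]-2,2,5a-trimethyl-3-[(triethylsilyl)oxy]octahydro-1-benzoxepin-7(2H)-one
Conditions: Et3SiOTf (0.3 equiv), 2,6-di-tert-butyl-4-methylpyridine, CH2Cl2, −78 °C; Et3N quench
Reagents that add atoms: none
Why: Silyl-triflate-promoted tandem oxacyclisation/carbacyclisation of a 1,5-diepoxide terminated by a silyl enol ether: the silylated terminal oxirane is opened at its tertiary carbon C2 by the neighbouring oxirane oxygen, and the resulting epoxonium ion is opened at its tertiary carbon C31 with inversion by C11 through a chair, which should give the trans-fused oxepane–cyclohexanone with C5, C31 and C35 derived from the oxiranes, the C11 side chain equatorial (also the thermodynamic epimer) and the silyl group relayed from the enol oxygen to O36.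

Step 21
Reactants: 30 (3R,5aR,6R,9aR)-6-[2-(benzyloxy)ethyl]-2,2,5a-trimethyl-3-[(triethylsilyl)oxy]octahydro-1-benzoxepin-7(2H)-one
Product: 31 (3R,5aR,6R,7S,9aR)-6-[2-(benzyloxy)ethyl]-2,2,5a,7-tetramethyl-3-[(triethylsilyl)oxy]decahydro-1-benzoxepin-7-ol
Conditions: MeLi, CeCl3, THF, −78 °C; aq. NH4Cl
Reagents that add atoms: methyllithium, [Li]C
Why: 1,2-Addition of the non-basic organocerium reagent to the enolisable ketone; attack should come from the equatorial direction, away from the axial C31 methyl group, giving the axial hydroxyl and equatorial methyl group at C8 (8S).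

Step 22
Reactants: 31 (3R,5aR,6R,7S,9aR)-6-[2-(benzyloxy)ethyl]-2,2,5a,7-tetramethyl-3-[(triethylsilyl)oxy]decahydro-1-benzoxepin-7-ol
Product: 32 (3R,5aR,6R,7S,9aR)-6-[2-(benzyloxy)ethyl]-2,2,5a,7-tetramethyl-3,7-bis[(triethylsilyl)oxy]decahydro-1-benzoxepine
Conditions: Et3SiOTf, 2,6-lutidine, CH2Cl2, 0 °C
Reagents that add atoms: triethylsilyl triflate, CC[Si](CC)(CC)OS(=O)(=O)C(F)(F)F
Why: Silylation of the hindered tertiary alcohol with the silyl triflate; the triethylsilyl ether resists O-to-C silyl migration in the later alkyllithium and prevents tetrahydrofuran formation from the iodide.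

Step 23
Reactants: 32 (3R,5aR,6R,7S,9aR)-6-[2-(benzyloxy)ethyl]-2,2,5a,7-tetramethyl-3,7-bis[(triethylsilyl)oxy]decahydro-1-benzoxepine
Product: 33 2-{(3R,5aR,6R,7S,9aR)-2,2,5a,7-tetramethyl-3,7-bis[(triethylsilyl)oxy]decahydro-1-benzoxepin-6-yl}ethanol
Conditions: H2 (1 atm), Pd/C, EtOAc, rt
Reagents that add atoms: none
Why: Hydrogenolysis of the benzyl ether in EtOAc should leave both silyl ethers in place.

Step 24
Reactants: 33 2-{(3R,5aR,6R,7S,9aR)-2,2,5a,7-tetramethyl-3,7-bis[(triethylsilyl)oxy]decahydro-1-benzoxepin-6-yl}ethanol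
Product: 34 (3R,5aR,6R,7S,9aR)-6-(2-iodoethyl)-2,2,5a,7-tetramethyl-3,7-bis[(triethylsilyl)oxy]decahydro-1-benzoxepine
Conditions: I2, PPh3, imidazole, CH2Cl2, 0 °C
Reagents that add atoms: iodine, II
Why: Appel-type iodination converts the primary alcohol into the iodide by SN2 displacement of the oxyphosphonium group.

Step 25
Reactants: 34 (3R,5aR,6R,7S,9aR)-6-(2-iodoethyl)-2,2,5a,7-tetramethyl-3,7-bis[(triethylsilyl)oxy]decahydro-1-benzoxepine; 20 (1R,3aR,8aR)-7-methoxy-1,4,4,6-tetramethyl-1-[(trimethylsilyl)oxy]-2,3,3a,4,8,8a-hexahydroazulen-5(1H)-one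
Product: 38 (1R,3aR,8aR)-5-{2-[(3R,5aR,6R,7S,9aR)-3,7-dihydroxy-2,2,5a,7-tetramethyldecahydro-1-benzoxepin-6-yl]ethyl}-1-hydroxy-1,4,4,6-tetramethyl-2,3,3a,4,8,8a-hexahydroazulen-7(1H)-one, via alkyllithium 35 (not isolated), via lithium alkoxide adduct 36 (not isolated), via silylated enone 37 (not isolated)
Conditions: 34 (1.3 equiv), t-BuLi (2.1 equiv per 34), Et2O/pentane, −78 °C; 20, −78 to 0 °C; then HF (5% aq.), MeCN, rt
Reagents that add atoms: water, O
Why: Stork–Danheiser sequence: iodine–lithium exchange gives a primary alkyllithium that adds to the C14 carbonyl of the β-methoxy enone (C28 carries no hydrogen), and acid then ionises the tertiary allylic alkoxide, hydrolyses the enol ether to the transposed enone C14=C16–C18=O and removes the three silyl groups; no stereocentre is formed.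

Step 26
Reactants: 38 (1R,3aR,8aR)-5-{2-[(3R,5aR,6R,7S,9aR)-3,7-dihydroxy-2,2,5a,7-tetramethyldecahydro-1-benzoxepin-6-yl]ethyl}-1-hydroxy-1,4,4,6-tetramethyl-2,3,3a,4,8,8a-hexahydroazulen-7(1H)-one
Product: 39 (1R,3aR,7R,8aR)-5-{2-[(3R,5aR,6R,7S,9aR)-3,7-dihydroxy-2,2,5a,7-tetramethyldecahydro-1-benzoxepin-6-yl]ethyl}-1,4,4,6-tetramethyl-1,2,3,3a,4,7,8,8a-octahydroazulene-1,7-diol
Conditions: (S)-2-methyl-CBS-oxazaborolidine (0.5 equiv), catecholborane (5 equiv), toluene/CH2Cl2, −78 to −40 °C; MeOH, then aq. NaOH work-up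
Reagents that add atoms: none
Why: Corey–Bakshi–Shibata reduction under reagent control: with the α-methylated alkenyl arm as the large group and C20H2 as the small one, the (S)-oxazaborolidine should deliver hydride 1,2 to give the 18R allylic alcohol (hydroxyl cis to H21 and H22), the free hydroxyls being capped in situ as borates.

Step 27
Reactants: 39 (1R,3aR,7R,8aR)-5-{2-[(3R,5aR,6R,7S,9aR)-3,7-dihydroxy-2,2,5a,7-tetramethyldecahydro-1-benzoxepin-6-yl]ethyl}-1,4,4,6-tetramethyl-1,2,3,3a,4,7,8,8a-octahydroazulene-1,7-diol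
Product: 40 CNP0203623.2 (14S,16R,18R,21R,22R,25R and 5R,8S,11R,31R,35R)
Conditions: VO(acac)2 (5 mol %), t-BuOOH (1.5 equiv, in decane), CH2Cl2, 0 °C to rt
Reagents that add atoms: tert-butyl hydroperoxide, CC(C)(C)OO
Why: Hydroxyl-directed epoxidation with vanadium and an alkyl hydroperoxide: the vanadate ester of the C18 hydroxyl should deliver oxygen to the same face of the only alkene, C14=C16, setting 14S and 16R under neutral conditions that the epoxy alcohol tolerates.

Compound list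
1 | 3,5-dimethoxy-4-methylbenzaldehyde | COc1cc(C=O)cc(OC)c1C | starting material
2 | triethyl phosphonoacetate | CCOC(=O)CP(=O)(OCC)OCC | starting material
3 | ethyl (2E)-3-(3,5-dimethoxy-4-methylphenyl)prop-2-enoate | CCOC(=O)/C=C/c1cc(OC)c(C)c(OC)c1 | intermediate
4 | ethyl 3-(3,5-dimethoxy-4-methylphenyl)propanoate | CCOC(=O)CCc1cc(OC)c(C)c(OC)c1 | intermediate
5 | ethyl 3-(2-formyl-3,5-dimethoxy-4-methylphenyl)propanoate | CCOC(=O)CCc1cc(OC)c(C)c(OC)c1C=O | intermediate
6 | ethyl 3-(2-formyl-3-hydroxy-5-methoxy-4-methylphenyl)propanoate | CCOC(=O)CCc1cc(OC)c(C)c(O)c1C=O | intermediate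
7 | ethyl 3-(3-hydroxy-5-methoxy-2,4-dimethylphenyl)propanoate | CCOC(=O)CCc1cc(OC)c(C)c(O)c1C | intermediate
8 | ethyl 3-{5-methoxy-2,4-dimethyl-3-[(triisopropylsilyl)oxy]phenyl}propanoate | CCOC(=O)CCc1cc(OC)c(C)c(O[Si](C(C)C)(C(C)C)C(C)C)c1C | intermediate
9 | 3-{5-methoxy-2,4-dimethyl-3-[(triisopropylsilyl)oxy]phenyl}propanoic acid | OC(=O)CCc1cc(OC)c(C)c(O[Si](C(C)C)(C(C)C)C(C)C)c1C | intermediate
10 | trimethylsilyldiazomethane | C[Si](C)(C)C=[N+]=[N-] | starting material
11 | 3-{5-methoxy-2,4-dimethyl-3-[(triisopropylsilyl)oxy]phenyl}propanoyl chloride | ClC(=O)CCc1cc(OC)c(C)c(O[Si](C(C)C)(C(C)C)C(C)C)c1C | intermediate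
12 | 1-diazo-4-{5-methoxy-2,4-dimethyl-3-[(triisopropylsilyl)oxy]phenyl}butan-2-one | [N-]=[N+]=CC(=O)CCc1cc(OC)c(C)c(O[Si](C(C)C)(C(C)C)C(C)C)c1C | intermediate
13 | norcaradiene valence isomer of 14 (cyclopropane C20–C21–C22 closed; all ring fusions cis) | O=C1CC[C@@]23C(C)=C(O[Si](C(C)C)(C(C)C)C(C)C)C(C)=C(OC)[C@@H]2[C@@H]13 | intermediate
14 | (8aR)-7-methoxy-4,6-dimethyl-5-[(triisopropylsilyl)oxy]-3,8a-dihydroazulen-1(2H)-one | O=C1CCC2=C(C)C(O[Si](C(C)C)(C(C)C)C(C)C)=C(C)C(OC)=C[C@@H]12 | intermediate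
15 | triisopropyl{[(8aS)-7-methoxy-4,6-dimethyl-1-methylidene-1,2,3,8a-tetrahydroazulen-5-yl]oxy}silane | C=C1CCC2=C(C)C(O[Si](C(C)C)(C(C)C)C(C)C)=C(C)C(OC)=C[C@@H]12 | intermediate
16 | (8aS)-7-methoxy-4,6-dimethyl-1-methylidene-2,3,8,8a-tetrahydroazulen-5(1H)-one | C=C1CCC2=C(C)C(=O)C(C)=C(OC)C[C@@H]12 | intermediate
17 | (1R,8aR)-1-hydroxy-7-methoxy-1,4,6-trimethyl-2,3,8,8a-tetrahydroazulen-5(1H)-one | C[C@@]1(O)CCC2=C(C)C(=O)C(C)=C(OC)C[C@@H]12 | intermediate
18 | (1R,3aR,4R,8aR)-1-hydroxy-7-methoxy-1,4,6-trimethyl-2,3,3a,4,8,8a-hexahydroazulen-5(1H)-one | C[C@@]1(O)CC[C@H]2[C@@H](C)C(=O)C(C)=C(OC)C[C@@H]12 | intermediate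
19 | (1R,3aR,4R,8aR)-7-methoxy-1,4,6-trimethyl-1-[(trimethylsilyl)oxy]-2,3,3a,4,8,8a-hexahydroazulen-5(1H)-one | C[C@@]1(O[Si](C)(C)C)CC[C@H]2[C@@H](C)C(=O)C(C)=C(OC)C[C@@H]12 | intermediate
20 | (1R,3aR,8aR)-7-methoxy-1,4,4,6-tetramethyl-1-[(trimethylsilyl)oxy]-2,3,3a,4,8,8a-hexahydroazulen-5(1H)-one | C[C@@]1(O[Si](C)(C)C)CC[C@H]2C(C)(C)C(=O)C(C)=C(OC)C[C@@H]12 | intermediate
21 | geranyl bromide [(2E)-1-bromo-3,7-dimethylocta-2,6-diene] | CC(C)=CCC/C(C)=C/CBr | starting material
22 | dimethyl (2-oxopropyl)phosphonate | COP(=O)(OC)CC(C)=O | starting material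
23 | dimethyl [(5E)-6,10-dimethyl-2-oxoundeca-5,9-dien-1-yl]phosphonate | COP(=O)(OC)CC(=O)CC/C=C(C)/CCC=C(C)C | intermediate
24 | (benzyloxy)acetaldehyde | O=CCOCc1ccccc1 | starting material
25 | (2E,7E)-1-(benzyloxy)-8,12-dimethyltrideca-2,7,11-trien-4-one | CC(C)=CCC/C(C)=C/CCC(=O)/C=C/COCc1ccccc1 | intermediate
26 | (2E,7E)-1-(benzyloxy)-10-[(2R)-3,3-dimethyloxiran-2-yl]-8-methyldeca-2,7-dien-4-one | O=C(/C=C/COCc1ccccc1)CC/C=C(C)/CC[C@H]1OC1(C)C | intermediate
27 | (2E)-1-(benzyloxy)-6-[(2R,3R)-3-methyl-3-(4-methylpent-3-en-1-yl)oxiran-2-yl]hex-2-en-4-one | O=C(/C=C/COCc1ccccc1)CC[C@H]1O[C@]1(C)CCC=C(C)C | intermediate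
28 | (2E)-1-(benzyloxy)-6-[(2R,3R)-3-{2-[(2R)-3,3-dimethyloxiran-2-yl]ethyl}-3-methyloxiran-2-yl]hex-2-en-4-one | O=C(/C=C/COCc1ccccc1)CC[C@H]1O[C@]1(C)CC[C@H]1OC1(C)C | intermediate
29 | {[(3Z)-6-(benzyloxy)-1-[(2R,3R)-3-{2-[(2R)-3,3-dimethyloxiran-2-yl]ethyl}-3-methyloxiran-2-yl]hex-3-en-3-yl]oxy}triethylsilane | CC[Si](CC)(CC)O/C(CC[C@H]1O[C@]1(C)CC[C@H]1OC1(C)C)=C\CCOCc1ccccc1 | intermediate
30 | (3R,5aR,6R,9aR)-6-[2-(benzyloxy)ethyl]-2,2,5a-trimethyl-3-[(triethylsilyl)oxy]octahydro-1-benzoxepin-7(2H)-one | CC1(C)O[C@@H]2CCC(=O)[C@H](CCOCc3ccccc3)[C@@]2(C)CC[C@H]1O[Si](CC)(CC)CC | intermediate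
31 | (3R,5aR,6R,7S,9aR)-6-[2-(benzyloxy)ethyl]-2,2,5a,7-tetramethyl-3-[(triethylsilyl)oxy]decahydro-1-benzoxepin-7-ol | CC1(C)O[C@@H]2CC[C@](C)(O)[C@H](CCOCc3ccccc3)[C@@]2(C)CC[C@H]1O[Si](CC)(CC)CC | intermediate
32 | (3R,5aR,6R,7S,9aR)-6-[2-(benzyloxy)ethyl]-2,2,5a,7-tetramethyl-3,7-bis[(triethylsilyl)oxy]decahydro-1-benzoxepine | CC1(C)O[C@@H]2CC[C@](C)(O[Si](CC)(CC)CC)[C@H](CCOCc3ccccc3)[C@@]2(C)CC[C@H]1O[Si](CC)(CC)CC | intermediate
33 | 2-{(3R,5aR,6R,7S,9aR)-2,2,5a,7-tetramethyl-3,7-bis[(triethylsilyl)oxy]decahydro-1-benzoxepin-6-yl}ethanol | CC1(C)O[C@@H]2CC[C@](C)(O[Si](CC)(CC)CC)[C@H](CCO)[C@@]2(C)CC[C@H]1O[Si](CC)(CC)CC | intermediate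
34 | (3R,5aR,6R,7S,9aR)-6-(2-iodoethyl)-2,2,5a,7-tetramethyl-3,7-bis[(triethylsilyl)oxy]decahydro-1-benzoxepine | CC1(C)O[C@@H]2CC[C@](C)(O[Si](CC)(CC)CC)[C@H](CCI)[C@@]2(C)CC[C@H]1O[Si](CC)(CC)CC | intermediate
35 | (2-{(3R,5aR,6R,7S,9aR)-2,2,5a,7-tetramethyl-3,7-bis[(triethylsilyl)oxy]decahydro-1-benzoxepin-6-yl}ethyl)lithium | CC1(C)O[C@@H]2CC[C@](C)(O[Si](CC)(CC)CC)[C@H](CC[Li])[C@@]2(C)CC[C@H]1O[Si](CC)(CC)CC | intermediate
36 | lithium C14-alkoxide of the 1,2-adduct of 35 to 20 (configuration at C14 immaterial) | CC1(C)O[C@@H]2CC[C@](C)(O[Si](CC)(CC)CC)[C@H](CCC3(O[Li])C(C)=C(OC)C[C@@H]4[C@@H](CC[C@@]4(C)O[Si](C)(C)C)C3(C)C)[C@@]2(C)CC[C@H]1O[Si](CC)(CC)CC | intermediate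
37 | tris-silyl ether of 38 (O36 and O10 triethylsilyl; O27 trimethylsilyl) | CC1(C)O[C@@H]2CC[C@](C)(O[Si](CC)(CC)CC)[C@H](CCC3=C(C)C(=O)C[C@@H]4[C@@H](CC[C@@]4(C)O[Si](C)(C)C)C3(C)C)[C@@]2(C)CC[C@H]1O[Si](CC)(CC)CC | intermediate
38 | (1R,3aR,8aR)-5-{2-[(3R,5aR,6R,7S,9aR)-3,7-dihydroxy-2,2,5a,7-tetramethyldecahydro-1-benzoxepin-6-yl]ethyl}-1-hydroxy-1,4,4,6-tetramethyl-2,3,3a,4,8,8a-hexahydroazulen-7(1H)-one | CC1(C)O[C@@H]2CC[C@](C)(O)[C@H](CCC3=C(C)C(=O)C[C@@H]4[C@@H](CC[C@@]4(C)O)C3(C)C)[C@@]2(C)CC[C@H]1O | intermediate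
39 | (1R,3aR,7R,8aR)-5-{2-[(3R,5aR,6R,7S,9aR)-3,7-dihydroxy-2,2,5a,7-tetramethyldecahydro-1-benzoxepin-6-yl]ethyl}-1,4,4,6-tetramethyl-1,2,3,3a,4,7,8,8a-octahydroazulene-1,7-diol | CC1(C)O[C@@H]2CC[C@](C)(O)[C@H](CCC3=C(C)[C@H](O)C[C@@H]4[C@@H](CC[C@@]4(C)O)C3(C)C)[C@@]2(C)CC[C@H]1O | intermediate
40 | CNP0203623.2 (14S,16R,18R,21R,22R,25R and 5R,8S,11R,31R,35R) | CC1(C)O[C@@H]2CC[C@](C)(O)[C@H](CC[C@@]34O[C@]3(C)[C@H](O)C[C@@H]3[C@@H](CC[C@@]3(C)O)C4(C)C)[C@@]2(C)CC[C@H]1O | target

Total step count: 27 (steps 1–15 for the hydroazulenone, 16–24 for the iodide, 25–27 for union and finish).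
Longest linear sequence: 18 steps (steps 1–15, then 25–27).

Steps most likely to fail

Step 9. The copper carbene may discriminate poorly between the two faces of the ortho-methylated, electron-rich ring, so that C21 is formed with low enantiomeric purity, and proton shift in the product may erode it further before step 10. The fallback sets out from 12 and comes back at 17. Diazoketone 12 is decomposed with achiral Rh2(OAc)4 (0.5 mol %, CH2Cl2, reflux), which gives 14 together with its mirror image, the (8aS)-azulenone F2, through 13 and the enantiomeric norcaradiene F1. The racemate is carried through steps 10 to 12 unchanged, so that the enantiomeric methylidene compound F3, the enantiomeric dienone F4 and the enantiomeric alcohol F5 accompany 15, 16 and 17. Alcohol 17 is then separated from F5 by preparative chromatography on a chiral stationary phase and continues with step 13.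

Step 25. Addition of the alkyllithium to the neopentyl-type C14 carbonyl may be slow, so that proton abstraction at C20 or silyl migration from oxygen to carbon within 35 consumes the nucleophile. The fallback sets out from 34 and 20 and comes back at 38; it replaces carbonyl addition by B-alkyl Suzuki–Miyaura coupling. Iodide 34 is dehydroiodinated (KOt-Bu, THF, 0 °C) to the vinyl compound F7, which is hydroborated with 9-BBN (THF, rt) to the B-alkyl-9-BBN F8, used without isolation. Ketone 20 is deprotonated at C20, the only acidic position once C28 is quaternary (KN(SiMe3)2, THF, −78 °C), and the dienolate is trapped on oxygen with PhNTf2 to give the dienyl triflate F9. Coupling of F8 with F9 (Pd(dppf)Cl2, AsPh3, Cs2CO3, DMF/THF/H2O, rt) forms C13–C14 and gives the methoxydiene F10. HF (5% aq.) in MeCN hydrolyses its enol ether and removes the silyl groups, through 37, to give 38.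

Step 13. The cationic iridium catalyst may lose activity before the tetrasubstituted, electron-poor C22=C28 bond is saturated. The fallback sets out from 17 and comes back at 20, bypassing 18 and 19; it is a dissolving-metal reductive methylation (Li, NH3/THF, −78 °C, then MeI). The enone C22=C28–C14=O should be reduced in preference to the electron-rich β-methoxy enone part. The free tertiary hydroxyl on the face of H21 can serve as the internal proton source for C22, which favours the cis ring fusion. The regiodefined C14/C28 enolate is methylated in the same flask to give the gem-dimethyl hydroxy ketone F6, and silylation of F6 with 1-(trimethylsilyl)imidazole returns to 20.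

Further compounds
F1 | step 9 | enantiomer of norcaradiene 13 | O=C1CC[C@]23C(C)=C(O[Si](C(C)C)(C(C)C)C(C)C)C(C)=C(OC)[C@H]2[C@H]13
F2 | step 9 | (8aS)-7-methoxy-4,6-dimethyl-5-[(triisopropylsilyl)oxy]-3,8a-dihydroazulen-1(2H)-one | O=C1CCC2=C(C)C(O[Si](C(C)C)(C(C)C)C(C)C)=C(C)C(OC)=C[C@H]12
F3 | step 9 | triisopropyl{[(8aR)-7-methoxy-4,6-dimethyl-1-methylidene-1,2,3,8a-tetrahydroazulen-5-yl]oxy}silane | C=C1CCC2=C(C)C(O[Si](C(C)C)(C(C)C)C(C)C)=C(C)C(OC)=C[C@H]12
F4 | step 9 | (8aR)-7-methoxy-4,6-dimethyl-1-methylidene-2,3,8,8a-tetrahydroazulen-5(1H)-one | C=C1CCC2=C(C)C(=O)C(C)=C(OC)C[C@H]12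
F5 | step 9 | (1S,8aS)-1-hydroxy-7-methoxy-1,4,6-trimethyl-2,3,8,8a-tetrahydroazulen-5(1H)-one | C[C@]1(O)CCC2=C(C)C(=O)C(C)=C(OC)C[C@H]12
F6 | step 13 | (1R,3aR,8aR)-1-hydroxy-7-methoxy-1,4,4,6-tetramethyl-2,3,3a,4,8,8a-hexahydroazulen-5(1H)-one | C[C@@]1(O)CC[C@H]2C(C)(C)C(=O)C(C)=C(OC)C[C@@H]12
F7 | step 25 | (3R,5aR,6R,7S,9aR)-6-ethenyl-2,2,5a,7-tetramethyl-3,7-bis[(triethylsilyl)oxy]decahydro-1-benzoxepine | CC1(C)O[C@@H]2CC[C@](C)(O[Si](CC)(CC)CC)[C@H](C=C)[C@@]2(C)CC[C@H]1O[Si](CC)(CC)CC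
F8 | step 25 | 9-(2-{(3R,5aR,6R,7S,9aR)-2,2,5a,7-tetramethyl-3,7-bis[(triethylsilyl)oxy]decahydro-1-benzoxepin-6-yl}ethyl)-9-borabicyclo[3.3.1]nonane | CC1(C)O[C@@H]2CC[C@](C)(O[Si](CC)(CC)CC)[C@H](CCB3C4CCCC3CCC4)[C@@]2(C)CC[C@H]1O[Si](CC)(CC)CC
F9 | step 25 | (1R,3aR,8aS)-7-methoxy-1,4,4,6-tetramethyl-1-[(trimethylsilyl)oxy]-1,2,3,3a,4,8a-hexahydroazulen-5-yl trifluoromethanesulfonate | C[C@@]1(O[Si](C)(C)C)CC[C@H]2C(C)(C)C(OS(=O)(=O)C(F)(F)F)=C(C)C(OC)=C[C@@H]12
F10 | step 25 | C18-methoxy-C14(C16),C18(C20)-diene coupling product (tris-silyl ether; C13–C14 bond formed) | CC1(C)O[C@@H]2CC[C@](C)(O[Si](CC)(CC)CC)[C@H](CCC3=C(C)C(OC)=C[C@@H]4[C@@H](CC[C@@]4(C)O[Si](C)(C)C)C3(C)C)[C@@]2(C)CC[C@H]1O[Si](CC)(CC)CC
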